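**Strategy**

Everything rests on disconnecting the cyclohexanol ring between C1, the carbinol carbon that carries OH and CH3, and C2, the carbon that carries bromine. This vicinal O/Br pair is dissonant and calls for umpolung at C2. In the key step an α-bromoalkylsamarium carbenoid, generated from a terminal 1,1-dibromide, adds to a tethered methyl ketone: one operation closes the six-membered ring and sets the tertiary alcohol, the secondary bromide and both new stereocentres under control of C4. The precursor is acyclic at this ring but already holds the (E,E)-diene and the bromo-oxane ring, joined by an alkenylzinc addition and a chirality-transferring Claisen rearrangement.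

Key step: step 8

Remark on the chemistry: (−)-linalool is taken as the commercial (R)-enantiomer; (−)-MIB, (2S)-3-exo-morpholinoisoborneol, is assumed to deliver organozinc nucleophiles to the Si face of aldehydes; the η5-cyclopentadienyl rings of the zirconium compounds are written as σ-bonded rings in the SMILES strings.

**Route**

Step 1
Reactants: 1 (R)-linalool
Product: 2 (3S,6R)-3-bromo-6-ethenyl-2,2,6-trimethyloxane
Conditions: TBCO (1.1 equiv), MeNO2, 0 °C → rt; chromatography
Reagents that add atoms: 2,4,4,6-tetrabromocyclohexa-2,5-dien-1-one (TBCO), O=C1C(Br)=CC(Br)(Br)C=C1Br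
Why: Bromonium-induced 6-endo bromoetherification, in which Br+ adds to the trisubstituted alkene rather than the vinyl group and the tertiary hydroxyl opens the bromonium ion at the tertiary carbon, so C6 keeps the configuration of linalool and C3 is set by the face of bromonium formation in a chair with equatorial bromine; the wanted 3S isomer is expected beside its C3 epimer and five-membered ethers and is separated.

Step 2
Reactants: 2 (3S,6R)-3-bromo-6-ethenyl-2,2,6-trimethyloxane
Product: 4 (2R,5S)-5-bromo-2,6,6-trimethyloxane-2-carbaldehyde, via secondary ozonide 3 (not isolated)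
Conditions: O3, CH2Cl2, −78 °C; then Me2S, −78 °C → rt
Reagents that add atoms: ozone, [O-][O+]=O
Why: Ozonolysis with reductive work-up should cleave the only C=C bond to a non-enolisable α-alkoxy aldehyde without touching either stereocentre or the secondary bromide.

Step 3
Reactants: 4 (2R,5S)-5-bromo-2,6,6-trimethyloxane-2-carbaldehyde
Product: 5 (3S,6R)-3-bromo-6-ethynyl-2,2,6-trimethyloxane
Conditions: dimethyl (1-diazo-2-oxopropyl)phosphonate, K2CO3, MeOH, 0 °C → rt
Reagents that add atoms: dimethyl (1-diazo-2-oxopropyl)phosphonate, COP(=O)(OC)C(=[N+]=[N-])C(C)=O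
Why: Ohira–Bestmann (Seyferth–Gilbert) homologation should work cleanly on this non-enolisable aldehyde, and the equatorial bromide has no antiperiplanar hydrogen for elimination under the mild base.

Step 4
Reactants: 6 hex-5-en-2-one; 7 methacrolein (2-methylprop-2-enal)
Product: 8 (2E)-2-methyl-6-oxohept-2-enal
Conditions: second-generation Hoveyda–Grubbs catalyst (H2IMes)Cl2Ru=CH(C6H4-2-OiPr) (3 mol %), 7 (3 equiv), CH2Cl2, 40 °C
Reagents that add atoms: none
Why: Olefin cross-metathesis of a terminal alkene with the 1,1-disubstituted, non-dimerising methacrolein should give the trisubstituted enal as the thermodynamically favoured E isomer with loss of ethene.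

Step 5
Reactants: 5 (3S,6R)-3-bromo-6-ethynyl-2,2,6-trimethyloxane; 8 (2E)-2-methyl-6-oxohept-2-enal
Product: 11 (5E,7S,8E)-9-[(2R,5S)-5-bromo-2,6,6-trimethyloxan-2-yl]-7-hydroxy-6-methylnona-5,8-dien-2-one, via alkenylzirconocene chloride 9 (not isolated), via alkenyl(methyl)zinc 10 (not isolated)
Conditions: 5, Cp2Zr(H)Cl, CH2Cl2, rt; Me2Zn, toluene, −65 °C; (−)-MIB (10 mol %), then 8, −30 → 0 °C; H2O
Reagents that add atoms: none
Why: syn-Hydrozirconation of the terminal alkyne gives the E-alkenyl metal, and after transmetalation to zinc the amino-alcohol-catalysed asymmetric 1,2-addition should take place at the aldehyde only (not the methyl ketone), with Si-face delivery under catalyst control setting C7 as S.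

Step 6
Reactants: 11 (5E,7S,8E)-9-[(2R,5S)-5-bromo-2,6,6-trimethyloxan-2-yl]-7-hydroxy-6-methylnona-5,8-dien-2-one; 12 butyl vinyl ether
Product: 14 (3S)-3-[(2E,4E)-5-[(2R,5S)-5-bromo-2,6,6-trimethyloxan-2-yl]penta-2,4-dien-2-yl]-6-oxoheptanal, via allyl vinyl ether 13 (not isolated)
Conditions: 12 (solvent), Pd(OCOCF3)2 (2 mol %), 4,7-diphenyl-1,10-phenanthroline (2 mol %), Et3N, 75 °C; evaporate; toluene, 110 °C; used without delay
Reagents that add atoms: none
Why: Palladium-catalysed vinyl ether exchange followed by Claisen rearrangement through the trisubstituted alkene, in a chair transition state with the alkenyl substituent of C7 equatorial, should transfer the S configuration of C7 to C3 of 14 and create the E trisubstituted alkene of the diene, the alternative [3,3] shift through the other alkene being blocked by the adjacent quaternary carbon.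

Step 7
Reactants: 14 (3S)-3-[(2E,4E)-5-[(2R,5S)-5-bromo-2,6,6-trimethyloxan-2-yl]penta-2,4-dien-2-yl]-6-oxoheptanal
Product: 15 (5S)-7,7-dibromo-5-[(2E,4E)-5-[(2R,5S)-5-bromo-2,6,6-trimethyloxan-2-yl]penta-2,4-dien-2-yl]heptan-2-one
Conditions: (PhO)3P, Br2, CH2Cl2, −78 °C; then 14, Et3N, −78 → −20 °C
Reagents that add atoms: bromine, BrBr
Why: Appel-type deoxygenative geminal dibromination of the aldehyde by the preformed triphenyl phosphite–bromine adduct should occur at low temperature, where the less electrophilic methyl ketone does not react and no free bromine or acid reaches the diene; no stereocentre is involved.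

Step 8
Reactants: 15 (5S)-7,7-dibromo-5-[(2E,4E)-5-[(2R,5S)-5-bromo-2,6,6-trimethyloxan-2-yl]penta-2,4-dien-2-yl]heptan-2-one
Product: 17 (1R,2S,4S)-2-bromo-4-[(2E,4E)-5-[(2R,5S)-5-bromo-2,6,6-trimethyloxan-2-yl]penta-2,4-dien-2-yl]-1-methylcyclohexan-1-ol, via α-bromoalkylsamarium diiodide 16 (not isolated)
Conditions: SmI2 (2.2 equiv), THF, −78 → −20 °C, slow addition of 15; then H2O (pH 7)
Reagents that add atoms: none
Why: Proposed new method: two single-electron transfers from SmI2 to the 1,1-dibromide should give the α-bromoalkylsamarium carbenoid 16, whose carbon–samarium bond adds to the tethered methyl ketone to form the C1–C2 bond, the samarium alkoxide being protonated on work-up. The closest known reaction types are the SmI2/CH2I2 iodomethylation of ketones, in which an α-halomethylsamarium adds to a carbonyl group and keeps its halogen, and the intramolecular samarium Barbier cyclisation of halo ketones; neither has been shown for a tethered higher 1,1-dibromoalkane. The cyclohexane ring closes in a 6-exo-trig mode, with the carbanionic carbon (C7 of 15, ring C2) attacking the carbonyl carbon (C2 of 15, ring C1). C1 and C2 should be set by a chair-like transition state in which the dienyl group on C4, the bromine on C2 and the ketone methyl group are equatorial, while the samarium-bound oxygen is axial and gauche to bromine as metal bridging of O and Br requires; this gives the 1R,2S bromohydrin with OH cis to Br. The step needs chemoselective reduction of the geminal dibromide beside the ketone, the secondary bromide of the oxane ring and the diene, which the much easier reduction of 1,1-dihalides by SmI2 in THF without HMPA should secure. It must also stop at the bromohydrin, for which only two equivalents of SmI2 and low temperature are used.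

**Compound list**

1 | (R)-linalool, (3R)-3,7-dimethylocta-1,6-dien-3-ol | C=C[C@](C)(O)CCC=C(C)C | starting material
2 | (3S,6R)-3-bromo-6-ethenyl-2,2,6-trimethyloxane | C=C[C@@]1(C)CC[C@H](Br)C(C)(C)O1 | intermediate
3 | 3-[(2R,5S)-5-bromo-2,6,6-trimethyloxan-2-yl]-1,2,4-trioxolane (secondary ozonide, epimers at the trioxolane carbon) | C1OOC(O1)[C@@]2(C)CC[C@H](Br)C(C)(C)O2 | intermediate
4 | (2R,5S)-5-bromo-2,6,6-trimethyloxane-2-carbaldehyde | O=C[C@@]1(C)CC[C@H](Br)C(C)(C)O1 | intermediate
5 | (3S,6R)-3-bromo-6-ethynyl-2,2,6-trimethyloxane | C#C[C@@]1(C)CC[C@H](Br)C(C)(C)O1 | intermediate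
6 | hex-5-en-2-one | CC(=O)CCC=C | starting material
7 | methacrolein (2-methylprop-2-enal) | CC(=C)C=O | starting material
8 | (2E)-2-methyl-6-oxohept-2-enal | CC(=O)CC/C=C(\C)C=O | intermediate
9 | chloro{(E)-2-[(2R,5S)-5-bromo-2,6,6-trimethyloxan-2-yl]ethenyl}bis(cyclopentadienyl)zirconium | Cl[Zr](/C=C/[C@@]1(C)CC[C@H](Br)C(C)(C)O1)(C1C=CC=C1)C1C=CC=C1 | intermediate
10 | {(E)-2-[(2R,5S)-5-bromo-2,6,6-trimethyloxan-2-yl]ethenyl}(methyl)zinc | C[Zn]/C=C/[C@@]1(C)CC[C@H](Br)C(C)(C)O1 | intermediate
11 | (5E,7S,8E)-9-[(2R,5S)-5-bromo-2,6,6-trimethyloxan-2-yl]-7-hydroxy-6-methylnona-5,8-dien-2-one | CC(=O)CC/C=C(\C)[C@@H](O)/C=C/[C@@]1(C)CC[C@H](Br)C(C)(C)O1 | intermediate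
12 | butyl vinyl ether (1-(ethenyloxy)butane) | C=COCCCC | starting material
13 | (5E,7S,8E)-9-[(2R,5S)-5-bromo-2,6,6-trimethyloxan-2-yl]-7-(ethenyloxy)-6-methylnona-5,8-dien-2-one | CC(=O)CC/C=C(\C)[C@@H](OC=C)/C=C/[C@@]1(C)CC[C@H](Br)C(C)(C)O1 | intermediate
14 | (3S)-3-[(2E,4E)-5-[(2R,5S)-5-bromo-2,6,6-trimethyloxan-2-yl]penta-2,4-dien-2-yl]-6-oxoheptanal | O=CC[C@H](CCC(C)=O)/C(C)=C/C=C/[C@@]1(C)CC[C@H](Br)C(C)(C)O1 | intermediate
15 | (5S)-7,7-dibromo-5-[(2E,4E)-5-[(2R,5S)-5-bromo-2,6,6-trimethyloxan-2-yl]penta-2,4-dien-2-yl]heptan-2-one | BrC(Br)C[C@H](CCC(C)=O)/C(C)=C/C=C/[C@@]1(C)CC[C@H](Br)C(C)(C)O1 | intermediate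
16 | {(3S)-1-bromo-3-[(2E,4E)-5-[(2R,5S)-5-bromo-2,6,6-trimethyloxan-2-yl]penta-2,4-dien-2-yl]-6-oxoheptyl}samarium diiodide (configuration at the metal-bearing carbon not defined) | I[Sm](I)C(Br)C[C@H](CCC(C)=O)/C(C)=C/C=C/[C@@]1(C)CC[C@H](Br)C(C)(C)O1 | intermediate
17 | (1R,2S,4S)-2-bromo-4-[(2E,4E)-5-[(2R,5S)-5-bromo-2,6,6-trimethyloxan-2-yl]penta-2,4-dien-2-yl]-1-methylcyclohexan-1-ol | C/C(=C\C=C\[C@@]1(C)CC[C@H](Br)C(C)(C)O1)[C@H]1CC[C@@](C)(O)[C@@H](Br)C1 | target

**Step count**

Total: 8 steps. Longest linear sequence: 7 steps (steps 1, 2, 3, 5, 6, 7, 8).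

**Steps most likely to fail**

1. Step 8, the step marked as a proposed new method. The carbenoid addition may discriminate poorly between the chair transition states, giving C1/C2 diastereomers. The bromohydrin may be reduced further with reductive elimination to the cyclohexene. The carbenoid may be protonated or undergo a 1,2-hydride shift before it reaches the ketone.
   The fallback uses known reactions only, sets out from 14 and comes back at 17. Aldehyde-selective Wittig methylenation (Ph3P=CH2 from Ph3PCH3Br and KN(SiMe3)2, THF, −78 °C) should give the terminal alkene F1. Kinetic enolisation of the methyl ketone (LiN(iPr)2, tBuMe2SiCl, THF, −78 °C) should give the silyl enol ether F2. Ring-closing metathesis with the second-generation Grubbs catalyst (H2IMes)(PCy3)Cl2Ru=CHPh should close the same C1–C2 bond as the double bond of the cyclic silyl enol ether F3. N-Bromosuccinimide (THF, −78 °C) should brominate F3 at C2, first giving the axial α-bromo ketone F4. This would be epimerised (LiBr, MeCN) towards the equatorial epimer F5, and the epimers separated. Addition of MeTi(OiPr)3 to F5 from the equatorial direction, the known way from 2-halocyclohexanones to cis-halohydrins, should then give 17.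

2. Step 7. Chemoselectivity may be lost, with the methyl ketone converted into a vinyl bromide, or bromine or HBr may add to the diene or ionise the doubly allylic ether.
   The fallback sets out from 14 and comes back at 15. Condensation of the aldehyde with one equivalent of hydrazine hydrate (EtOH, 0 °C) should give the aldehyde hydrazone F6. Oxidative bromination of F6 with CuBr2 and LiOtBu (THF, rt) should pass through the diazoalkane and give 15 with loss of nitrogen, without a phosphorus–bromine reagent.

3. Step 6. Vinyl transfer to the hindered doubly allylic alcohol may stay incomplete, the allylic C–O bond may ionise, or the keto aldehyde may cyclise by aldol reaction during heating.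
   The fallback sets out from 11 and comes back at 14. Johnson–Claisen rearrangement (MeC(OEt)3, cat. EtCO2H, 120 °C), which needs no preformed vinyl ether and has the same chair-controlled chirality transfer, should give the ethyl ester F7. Saponification (LiOH, THF/H2O) should give the acid F8. Thioesterification (EtSH, DCC, DMAP) should give the S-ethyl thioester F9. Fukuyama reduction (Et3SiH, Pd/C, acetone) should then give 14 without reducing the ketone.

**Further compounds**

F1 | step 8 | (5S)-5-[(2E,4E)-5-[(2R,5S)-5-bromo-2,6,6-trimethyloxan-2-yl]penta-2,4-dien-2-yl]oct-7-en-2-one | C=CC[C@H](CCC(C)=O)/C(C)=C/C=C/[C@@]1(C)CC[C@H](Br)C(C)(C)O1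
F2 | step 8 | tert-butyl(dimethyl){[(5S)-5-[(2E,4E)-5-[(2R,5S)-5-bromo-2,6,6-trimethyloxan-2-yl]penta-2,4-dien-2-yl]octa-1,7-dien-2-yl]oxy}silane | C=CC[C@H](CCC(=C)O[Si](C)(C)C(C)(C)C)/C(C)=C/C=C/[C@@]1(C)CC[C@H](Br)C(C)(C)O1
F3 | step 8 | tert-butyl(dimethyl){[(4S)-4-[(2E,4E)-5-[(2R,5S)-5-bromo-2,6,6-trimethyloxan-2-yl]penta-2,4-dien-2-yl]cyclohex-1-en-1-yl]oxy}silane | C/C(=C\C=C\[C@@]1(C)CC[C@H](Br)C(C)(C)O1)[C@H]1CCC(O[Si](C)(C)C(C)(C)C)=CC1
F4 | step 8 | (2R,4S)-2-bromo-4-[(2E,4E)-5-[(2R,5S)-5-bromo-2,6,6-trimethyloxan-2-yl]penta-2,4-dien-2-yl]cyclohexan-1-one (axial bromide) | C/C(=C\C=C\[C@@]1(C)CC[C@H](Br)C(C)(C)O1)[C@H]1CCC(=O)[C@H](Br)C1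
F5 | step 8 | (2S,4S)-2-bromo-4-[(2E,4E)-5-[(2R,5S)-5-bromo-2,6,6-trimethyloxan-2-yl]penta-2,4-dien-2-yl]cyclohexan-1-one (equatorial bromide) | C/C(=C\C=C\[C@@]1(C)CC[C@H](Br)C(C)(C)O1)[C@H]1CCC(=O)[C@@H](Br)C1
F6 | step 7 | (5S)-5-[(2E,4E)-5-[(2R,5S)-5-bromo-2,6,6-trimethyloxan-2-yl]penta-2,4-dien-2-yl]-7-hydrazinylideneheptan-2-one | NN=CC[C@H](CCC(C)=O)/C(C)=C/C=C/[C@@]1(C)CC[C@H](Br)C(C)(C)O1
F7 | step 6 | ethyl (3S)-3-[(2E,4E)-5-[(2R,5S)-5-bromo-2,6,6-trimethyloxan-2-yl]penta-2,4-dien-2-yl]-6-oxoheptanoate | CCOC(=O)C[C@H](CCC(C)=O)/C(C)=C/C=C/[C@@]1(C)CC[C@H](Br)C(C)(C)O1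
F8 | step 6 | (3S)-3-[(2E,4E)-5-[(2R,5S)-5-bromo-2,6,6-trimethyloxan-2-yl]penta-2,4-dien-2-yl]-6-oxoheptanoic acid | OC(=O)C[C@H](CCC(C)=O)/C(C)=C/C=C/[C@@]1(C)CC[C@H](Br)C(C)(C)O1
F9 | step 6 | S-ethyl (3S)-3-[(2E,4E)-5-[(2R,5S)-5-bromo-2,6,6-trimethyloxan-2-yl]penta-2,4-dien-2-yl]-6-oxoheptanethioate | CCSC(=O)C[C@H](CCC(C)=O)/C(C)=C/C=C/[C@@]1(C)CC[C@H](Br)C(C)(C)O1
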